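**Assumption:** the target SMILES has no stereocentres and no stereogenic double bonds (both alkenes end in CMe2), so the molecule is achiral and the "single enantiomer" requirement needs no stereocontrol. This route is a paper proposal; nothing here has been run.

## Retrosynthetic overview

1. Target ⇐ reduction and deacetylation of a B-ring methoxy-p-quinone ⇐ CAN oxidative demethylation of a 2',4',5'-trimethoxy B ring (latent hydroquinone, so no acid-labile groups are ever removed next to the prenyls).
2. Ring C is the only ring formed: a one-step thermal Mentzer annulation of unprotected phloroglucinol (ring A) with an α-prenyl aroylacetate, via an α-oxoketene. It makes C4–C4a and O1–C2 and brings the 3-prenyl in already installed, avoiding the usual chalcone or Baker–Venkataraman sequence and late C3 functionalisation.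
3. α-Prenyl β-ketoester ⇐ aldol/oxidation of the B-ring aldehyde with ethyl 5-methylhex-4-enoate (Johnson–Claisen).
4. B-ring aldehyde ⇐ 1,2,4-trimethoxybenzene by directed ortho-metalation/prenylation at C3, then Vilsmeier formylation at C5.
5. Ring order: A and B are bought as arenes; pyranone C is closed in step 6; the B-ring oxidation level is adjusted last.

Numbers are given to substrates, products and carbon-contributing reagents; water, bases, oxidants and solvents are named in the conditions only.

## Route

**Step 1**
Reactants: 1, 1,2,4-trimethoxybenzene; 2, prenyl bromide (1-bromo-3-methylbut-2-ene)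
Product: 3, 1,2,4-trimethoxy-3-(3-methylbut-2-en-1-yl)benzene
Conditions: n-BuLi (1.1 equiv), TMEDA, THF, 0 °C → rt, 2 h; then CuBr·SMe2 (10 mol %), 2 (1.2 equiv), −78 °C → rt
Reagents that add atoms: prenyl bromide, CC(C)=CCBr
Why: Directed ortho-metalation occurs at C3, the C–H flanked by two methoxy groups, and copper-catalysed SN2 coupling of the aryllithium with prenyl bromide gives the linear prenyl arene.

**Step 2**
Reactants: 3; 4, N,N-dimethylformamide
Product: 5, 2,4,5-trimethoxy-3-(3-methylbut-2-en-1-yl)benzaldehyde
Conditions: POCl3 (1.5 equiv), DMF, 0 → 65 °C, 3 h; then aq. NaOAc, 0 °C → rt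
Reagents that add atoms: DMF, CN(C)C=O (formyl carbon); water, O (carbonyl oxygen on iminium hydrolysis)
Why: Vilsmeier–Haack formylation goes to C5, the only position activated by two methoxy groups (ortho to 4-OMe, para to 2-OMe; the 3-methyl analogue is known to formylate there), and the DMF-buffered medium should spare an isolated trisubstituted alkene that has no free ortho-phenol.

**Step 3**
Reactants: 6, 2-methylbut-3-en-2-ol; 7, triethyl orthoacetate
Product: 8, ethyl 5-methylhex-4-enoate
Conditions: 7 (4 equiv), EtCO2H (5 mol %), neat, 140 °C, EtOH distilled off, 5 h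
Reagents that add atoms: triethyl orthoacetate, CCOC(C)(OCC)OCC
Why: Johnson–Claisen rearrangement: the mixed ketene acetal of the tertiary allylic alcohol undergoes a [3,3]-sigmatropic shift to the γ,δ-unsaturated ester carrying the gem-dimethyl alkene.

**Step 4**
Reactants: 5; 8
Product: 9, ethyl 2-{hydroxy[2,4,5-trimethoxy-3-(3-methylbut-2-en-1-yl)phenyl]methyl}-5-methylhex-4-enoate, as a mixture of racemic syn and anti diastereomers
Conditions: LDA (1.15 equiv), 8 (1.2 equiv), THF, −78 °C, 30 min; then 5, −78 °C, 1 h; AcOH quench at −78 °C
Reagents that add atoms: none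
Why: Lithium ester-enolate aldol addition to a non-enolisable aldehyde; the two new stereocentres form unselectively and both are erased later (the carbinol in step 5, the α-carbon when it becomes sp2 C3 in step 6).

**Step 5**
Reactants: 9
Product: 10, ethyl 5-methyl-2-[2,4,5-trimethoxy-3-(3-methylbut-2-en-1-yl)benzoyl]hex-4-enoate (racemic, keto/enol mixture)
Conditions: Dess–Martin periodinane (1.4 equiv), NaHCO3, CH2Cl2, 0 °C → rt
Reagents that add atoms: none
Why: Dess–Martin oxidation of the secondary benzylic alcohol under buffered neutral conditions gives the β-ketoester without touching either alkene.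

**Step 6 (key step)**
Reactants: 10; 11, phloroglucinol (anhydrous, 2 equiv)
Product: 12, 5,7-dihydroxy-3-(3-methylbut-2-en-1-yl)-2-[2,4,5-trimethoxy-3-(3-methylbut-2-en-1-yl)phenyl]-4H-chromen-4-one
Conditions: neat melt, Ar, 240 °C (microwave, open vessel), 10–15 min; alternatively Ph2O, 250 °C, 1 h
Reagents that add atoms: none beyond reactant 11 (Oc1cc(O)cc(O)c1); EtOH and H2O are lost
Why: Mentzer (Simonis-type) thermal chromone synthesis: loss of EtOH from the enolised β-ketoester gives an α-oxoketene that C-acylates threefold-symmetric phloroglucinol (one regioisomer only), and the ortho-OH then condenses with the aryl ketone to close the pyranone. The reaction type is known for α-alkyl aroylacetates giving 3-alkylflavones, and the 2'-oxygen being a methyl ether blocks lactonisation to a 4-hydroxycoumarin; the α-prenyl, ortho-methoxy substrate is an untested extension.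

**Step 7**
Reactants: 12; 13, acetic anhydride
Product: 14, 5,7-diacetoxy-3-(3-methylbut-2-en-1-yl)-2-[2,4,5-trimethoxy-3-(3-methylbut-2-en-1-yl)phenyl]-4H-chromen-4-one
Conditions: Ac2O (5 equiv), pyridine, DMAP (cat.), rt → 50 °C, 4 h
Reagents that add atoms: acetic anhydride, CC(=O)OC(C)=O
Why: Standard phenol acetylation (DMAP and warming overcome the chelated 5-OH), which deactivates the A ring towards Ce(IV) oxidation and nitration in the next step.

**Step 8**
Reactants: 14
Product: 15, 5,7-diacetoxy-2-[4-methoxy-5-(3-methylbut-2-en-1-yl)-3,6-dioxocyclohexa-1,4-dien-1-yl]-3-(3-methylbut-2-en-1-yl)-4H-chromen-4-one (the B-ring 2',5'-p-quinone)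
Conditions: (NH4)2Ce(NO3)6 (2.7 equiv), MeCN/H2O 3:1, 0 °C, 20 min
Reagents that add atoms: water, O (both quinone oxygens; two MeOH are lost)
Why: CAN oxidative demethylation of a p-dimethoxyarene to the p-benzoquinone, as used on prenylated polymethoxyarenes in ubiquinone-type syntheses; only the 2'/5' methoxy pair is para, so the 4'-OMe stays as the vinylogous ester while the acetylated A ring and isolated alkenes are inert at 0 °C.

**Step 9**
Reactants: 15
Product: 16, heteroartonin A, 5,7-dihydroxy-2-[2,5-dihydroxy-4-methoxy-3-(3-methylbut-2-en-1-yl)phenyl]-3-(3-methylbut-2-en-1-yl)-4H-chromen-4-one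
Conditions: Na2S2O4 (6 equiv), THF/H2O, rt, 15 min; then K2CO3 (4 equiv), degassed MeOH, 0 °C → rt, 1 h, Ar; AcOH to pH 5
Reagents that add atoms: none
Why: Dithionite reduces the quinone to the hydroquinone, and base methanolysis of the two aryl acetates under oxygen-free, reducing conditions prevents re-oxidation; no acid is used, so the 2'-OH cannot cyclise onto either prenyl group.

## Compound list

1 | 1,2,4-trimethoxybenzene | COc1ccc(OC)c(OC)c1 | starting material
2 | prenyl bromide (1-bromo-3-methylbut-2-ene) | CC(C)=CCBr | starting material
3 | 1,2,4-trimethoxy-3-(3-methylbut-2-en-1-yl)benzene | COc1ccc(OC)c(CC=C(C)C)c1OC | intermediate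
4 | N,N-dimethylformamide | CN(C)C=O | starting material (reagent)
5 | 2,4,5-trimethoxy-3-(3-methylbut-2-en-1-yl)benzaldehyde | COc1cc(C=O)c(OC)c(CC=C(C)C)c1OC | intermediate
6 | 2-methylbut-3-en-2-ol | CC(C)(O)C=C | starting material
7 | triethyl orthoacetate | CCOC(C)(OCC)OCC | starting material
8 | ethyl 5-methylhex-4-enoate | CCOC(=O)CCC=C(C)C | intermediate
9 | ethyl 2-{hydroxy[2,4,5-trimethoxy-3-(3-methylbut-2-en-1-yl)phenyl]methyl}-5-methylhex-4-enoate (racemic syn/anti mixture) | CCOC(=O)C(CC=C(C)C)C(O)c1cc(OC)c(OC)c(CC=C(C)C)c1OC | intermediate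
10 | ethyl 5-methyl-2-[2,4,5-trimethoxy-3-(3-methylbut-2-en-1-yl)benzoyl]hex-4-enoate (racemic) | CCOC(=O)C(CC=C(C)C)C(=O)c1cc(OC)c(OC)c(CC=C(C)C)c1OC | intermediate
11 | phloroglucinol (benzene-1,3,5-triol) | Oc1cc(O)cc(O)c1 | starting material
12 | 5,7-dihydroxy-3-prenyl-2-(2,4,5-trimethoxy-3-prenylphenyl)-4H-chromen-4-one | COc1cc(-c2oc3cc(O)cc(O)c3c(=O)c2CC=C(C)C)c(OC)c(CC=C(C)C)c1OC | intermediate
13 | acetic anhydride | CC(=O)OC(C)=O | starting material (reagent)
14 | 5,7-diacetoxy-3-prenyl-2-(2,4,5-trimethoxy-3-prenylphenyl)-4H-chromen-4-one | COc1cc(-c2oc3cc(OC(C)=O)cc(OC(C)=O)c3c(=O)c2CC=C(C)C)c(OC)c(CC=C(C)C)c1OC | intermediate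
15 | 5,7-diacetoxy-2-(4-methoxy-3,6-dioxo-5-prenylcyclohexa-1,4-dien-1-yl)-3-prenyl-4H-chromen-4-one | COC1=C(CC=C(C)C)C(=O)C(c2oc3cc(OC(C)=O)cc(OC(C)=O)c3c(=O)c2CC=C(C)C)=CC1=O | intermediate
16 | heteroartonin A | COc1c(O)cc(-c2oc3cc(O)cc(O)c3c(=O)c2CC=C(C)C)c(O)c1CC=C(C)C | target

## Step count and risks

**Total steps:** 9. **Longest linear sequence:** 8 (steps 1, 2, 4, 5, 6, 7, 8, 9, from 1,2,4-trimethoxybenzene). Step 3 is a one-step side branch.

**Three steps most likely to fail, with fallbacks:**

1. **Step 6 (Mentzer annulation at 240 °C).** Risks are thermal damage to the two prenyl groups, slow ketene formation from the hindered α-substituted ketoester, and coumarin by-products. Fallback: drop the one-step annulation and build ring C stepwise at low temperature. Oxidise 5 to the benzoic acid, esterify 2-hydroxy-4,6-bis(methoxymethoxy)acetophenone with it, carry out a Baker–Venkataraman rearrangement, C-prenylate the 1,3-diketone, cyclodehydrate, and rejoin the route at the CAN step.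

2. **Step 2 (Vilsmeier formylation with a prenyl group present).** Risks are HCl addition to the alkene and incomplete C5 selectivity. Fallback: install the side chain after the aldehyde with full regiocontrol. Start from commercial 2-hydroxy-4,5-dimethoxybenzaldehyde, O-allylate, run an aromatic Claisen rearrangement (C3 is the only free ortho position), O-methylate, and convert allyl to prenyl by cross-metathesis with 2-methyl-2-butene to reach 5.

3. **Step 8 (CAN oxidative demethylation).** Risks are attack on the prenyl alkenes, ortho-quinone formation, or over-oxidation. Fallback: abandon the latent-quinone strategy. Carry the 2',5'-oxygens as MOM ethers from 2-methoxyhydroquinone (the same C3 lithiation/prenylation applies), form ring C by a low-temperature method (ynone iodocyclisation then Stille prenylation at C3, or Baker–Venkataraman), and finish with mild HCl/MeOH removal of the MOM groups.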